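Count what the gas can pay for, then ask what else spends first end groups.

in all of them: gas 23 mM (held)

| flask | first end groups | third end groups | remark | time |
|---|---|---|---|---|
| north | 0.43 M | 0.043 M | run made earlier |  |
| south | 0.43 M | 0.029 M | run made earlier |  |
| north-west | 0.43 M | 0.065 M | run made earlier |  |
| east | 0.86 M | 0.043 M | run made earlier |  |
| cedar | 0.43 M | 0.0430 M | everything together at the start | 8.0 h |
| oak | 0.43 M (fed, over 3.0 h) | 0.0430 M | all else is in the flask from the start; the feed brings no volume worth counting | 8.0 h |
| maple | 0.43 M | 0.0430 M (fed, over 3.0 h) | all else is in the flask from the start; the feed brings no volume worth counting | 8.0 h |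

| run | time / h | links / % |
|---|---|---|
| north | 1.50 | 9.2 |
| north | 3.00 | 24.5 |
| north | 5.00 | 46.8 |
| north | 6.00 | 55.6 |
| north | 8.00 | 67.1 |
| south | 0.417 | 2.4 |
| south | 0.667 | 5.2 |
| south | 1.33 | 10.8 |
| south | 2.50 | 22.7 |
| south | 5.00 | 49.4 |
| north-west | 1.00 | 3.6 |
| north-west | 2.00 | 10.9 |
| north-west | 3.00 | 20.4 |
| north-west | 4.00 | 31.9 |
| north-west | 5.00 | 41.6 |
| east | 0.417 | 1.2 |
| east | 1.33 | 4.3 |
| east | 2.00 | 7.7 |
| east | 3.00 | 12.5 |
| east | 5.00 | 25.3 |

(scatter of a reading: 0.5 percentage points)

- at the start none of the gas is in solution

* which flask leads in amount of links, in percent of the first end groups charged ("all alike" within 1.5 percentage points) (cedar / oak / maple / all alike)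
* how much links is there at the end, in percent of the first end groups charged: cedar
* how much links is there at the end, in percent of the first end groups charged: oak
* how much links is there at the end, in percent of the first end groups charged: maple

Two chemists dispute these flasks. Both start from the steady slope. By my own reading, north gains 0.0479 M h⁻¹ of links between 3.00 h and 5.00 h. East, with twice the first end groups, holds 0.218 M of links at 5.00 h, and north holds 0.201 M. So the first chemist calls uptake of gas the rate-limiting step. South leads north-west by 0.0335 M of links at 5.00 h, and south has 0.0360 M less third end groups. So third end groups seem to cost one gas each.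

My own sum at 8.0 h, slope times time less the third end groups, gives 79.2%. This is the gas budget: the links a steady gas supply pays for by a given time, after third end groups are served, in percent of the first end groups charged. Cedar, oak and maple have equal budgets, since gas, charges and time match.

The forecast is the first chemist's: all alike, with cedar 67%, oak 65.5% and maple 67.5%. These numbers are not my sum, and each stands lower than it. "Oak loses a little while first end groups are scarce," it says.

The second chemist looks at north's end. North reaches 67.1%, lower than the budget. Its last slope, 0.0247 M h⁻¹, is about half the earlier one. Yet 0.141 M of first end groups is not in links. She suspects a side route that spends them where they stand concentrated. A slow feed should spare them, so she puts oak first, between 67.1% and 79.2%.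

The flask gives oak: cedar 67.4%, oak 73.6%, maple 68.4%.

    gas ⇌ second end groups, rate k1*(csat - [second end groups]) (kL = 2.38 h⁻¹)
    second end groups → decomposed reagent (k = 0.191 h⁻¹)
    2 first end groups → homo dimer (k = 0.173 M⁻¹ h⁻¹)
    first end groups + second end groups → links (k = 92.4 M⁻¹ h⁻¹)
    second end groups + third end groups → links of the second sort (k = 1790 M⁻¹ h⁻¹)

Oak's 73.6% stands lower than the budget. In cedar the midpoint of the turnover up to 8.0 h into homo dimer comes at 1.29 h, earlier than that into links at 3.78 h, and homo dimer, counted as two first end groups, stands at 30.2% in cedar against 18.8% in oak at 8.00 h. The first chemist's all alike does hold at 4.00 h: links stand at 36.1% in cedar, 35.5% in oak and 36.3% in maple, inside the margin of 1.5 percentage points.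

Take a neighbour like cedar with 0.73 M of first end groups. The same gas gives a budget of 46.7%, and that flask gives 46.1%.

Readings and results were computed for an exercise; scatter was added.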